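## The problem

Compound 18, (3R)-3-[2,3-dihydroxy-4-methoxy-5-(2-methylbut-3-en-2-yl)phenyl]-3,7-dihydroxychroman-4-one, is a 3-hydroxyisoflavanone. Ring A (a resorcinol) is fused to the pyranone ring C, and C3 of ring C carries both ring B and a tertiary hydroxyl next to the C4 ketone. C3 is the only stereocentre and is fully substituted. No second centre exists to control it, so a chiral catalyst must set it; because it bears no hydrogen, it cannot epimerise once made. Ring B is pentasubstituted, with free phenols at C2' and C3', a methoxyl at C4' and a 1,1-dimethylallyl group at C5'. That group can only arrive by a [3,3] shift from O4', so O4' must be allylated, rearranged and only then methylated, while O2' and O3' are kept distinct from it. The molecule tolerates little: the catechol oxidises in base and air, the tertiary benzylic α-ketol can ionise in acid or undergo a ketol shift in strong base, and the terminal alkene rules out hydrogenolysis and electrophilic oxidants. The last protecting groups therefore have to be fluoride-labile silyl ethers. The feature that opens the route is the array O1–C2H2–C3(OH)–C4(=O). Its C3–O and C2–O1 bonds are what remains of a terminal α,β-epoxy ketone after the phenolic oxygen on C8a of ring A has attacked the CH2, and that epoxy ketone is the oxidation product of an α-methylene ketone joining the two aryl rings.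

## Retrosynthesis

**18 from 17.** The two O–Si bonds on ring B are cut last. Silyl ethers are the only masks for the catechol that come off without acid, base or hydrogen, and removing them at the end keeps the air-sensitive catechol out of every earlier step. The forward reaction only needs buffered fluoride.

**17 from 14, through 15 and 16.** The O1–C2 and C3–O bonds are cut together, which opens ring C and leads back to enone 14, a 1,2-diarylprop-2-en-1-one with all four phenols silylated. The neighbouring cuts are hydroxylation of an isoflavanone enolate at C3 and an acyloin-type C3–C4 closure. The first needs a stoichiometric chiral oxidant on an enolate that can expel the ring oxygen. The second is weighed below. The epoxide route creates the stereocentre with a catalyst and leaves it untouched during ring closure. The precursor 14 has no stereocentre and no heterocycle. The forward reaction must do four things: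
- epoxidise the electron-poor alkene enantioselectively without touching the monosubstituted alkene;
- keep the ring A phenol masked until the epoxide exists;
- free that phenol selectively afterwards;
- open the oxirane at CH2 and not at C3.

**14 from 13, then 9 and 11.** The ketone is taken back to the carbinol 13, and the C3–C4 bond is cut to give an α-arylvinyl nucleophile and aldehyde 11. The acetyl group of a ring B acetophenone maps directly onto C3 and C2, so no homologation is needed. A deoxybenzoin/methylenation route would need a ring B arylacetic acid and acidic acylation conditions that the 1,1-dimethylallyl group would not survive. The obvious vinyllithium (from a sulfonylhydrazone) is rejected because a carbanion 1,4 to an aryl O–Si bond is set up for O-to-C silyl migration (retro-Brook). The vinyl unit is therefore delivered as the triflate 9 and coupled through chromium (12), whose covalent C–Cr bond does not attack silicon. Both fragments are simple arenes, and the carbinol centre of 13 is irrelevant because it is oxidised.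

**9 from 8, and 11 from 10.** The triflate is the enol derivative of methyl ketone 8, and the aldehyde is bis-silylated 2,4-dihydroxybenzaldehyde 10. Both steps are single functional-group changes. The enolisation must be done cold so that the enolate does not take the neighbouring silyl group.

**8 from 7, 4, 3, and 1 with 2.** The O4–CH3 bond, the C5–C(CH3)2 bond (by Claisen retron, back to the O4 prenyl ether) and the two O–Si bonds are cut in turn, ending at gallacetophenone 1 and prenyl bromide 2. The order is dictated by regiochemistry:
- O4 is the most acidic phenol of 1 and takes the prenyl group first.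
- O2 and O3 are then silylated, so O4 is the only oxygen that can rearrange and later be methylated.
- C5 is the only free ortho position for the [3,3] shift.
- Methylation comes last because O4 must first deliver the allyl group.

The silyl groups installed in step 2 are the ones removed in step 10, so no protecting-group exchange is needed.

## Roads not taken

**Alternative 1: carbene, alcohol and formaldehyde assemble C3.** The cut is C2–C3 and C3–O. Rh2(OAc)4 would convert diazo ketone A1 into a carbene at C3, 4-methoxybenzyl alcohol would add to give an oxonium ylide, and formaldehyde would trap it under a chiral phosphoric acid to give the open-chain ether alcohol A2. Ring C would be closed afterwards by displacement of the ring A fluoride.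
- Merits: C3 is built with its oxygen and C2 in one convergent step. No enone is present that could cyclise racemically. The later ring closure has no regiochemical branch. In these respects it is cleaner than the chosen plan.
- Weak points: formaldehyde is the smallest and least discriminating electrophile for ylide trapping, and it competes with the simple 1,2-proton shift. The carbene sits ortho to a silyloxy oxygen and in a molecule with a vinyl group. The 4-methoxybenzyl ether on a tertiary centre must later be removed oxidatively or with acid beside an electron-rich ring. A1 needs a deoxybenzoin and a diazo transfer, and three operations follow the key step.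
- Comparison: the chosen plan offers a catalytic asymmetric step of a known substrate class, one step after the key step, and no diazo compound or extra protecting group.

**Alternative 2: dearomatising a pterocarpene.** The cut is the C3–O bond and the C4 carbonyl. A chiral Mn(salen)Cl complex with NaOCl would epoxidise the furan double bond of pterocarpene A3, and water would open the epoxide at the ketal carbon to give ketol A4 with the 2'-phenol released.
- Merits: the whole skeleton and ring C exist before the stereocentre is made, and there is no question of epoxide regiochemistry or premature cyclisation. Here it is better than the chosen plan.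
- Weak points: the alkene is tetrasubstituted and part of an aromatic benzofuran, a class much less established for enantioselective oxo transfer than chromenes. NaOCl in the presence of a very electron-rich arene and a newly freed phenol invites chlorination and quinone formation. A3 requires an isoflavonoid with O2' and O3' already differentiated, which is no shorter than reaching 14.
- Comparison: the chosen plan uses base-free H2O2, which leaves electron-rich arenes alone, a proven substrate class for the asymmetric step, and a precursor made by one fragment coupling.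

**Alternative 3: carbene-catalysed crossed benzoin.** The cut is C3–C4. A chiral triazolium-derived carbene would turn the aldehyde of keto aldehyde A5 into an acyl anion equivalent that adds to the tethered ring B ketone, giving the tris-silyl ether A6.
- Merits: this is the closest competitor. Asymmetric aldehyde–ketone benzoin closure is an established entry to 3-hydroxychroman-4-ones, the reaction is redox-neutral, no dimerisation-prone enone is involved, and the step count from ketone 8 is about the same. On precedent for the ring system it is at least as good as the chosen plan.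
- Weak points for this target: the acceptor is a hindered aryl ketone on an electron-rich ring flanked by a silyloxy group. The aryloxymethyl ketone of A5 has an acidic CH2, so the base needed for alkylation and for carbene generation can drive the intramolecular aldol that leads to 2-aroylbenzofurans (Rap–Stoermer condensation). α-Bromination of 8 must spare the vinyl group and the activated arene. The C–C bond formation is reversible.
- Comparison: in the chosen plan the C3–C4 bond is made earlier by a chromium addition that does not depend on the electrophilicity of the ring B ketone, and the stereocentre is formed in an irreversible C–O closure.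

Key step: step 9

Assumption: the sense of induction of the chiral N,N'-dioxide–Sc(OTf)3 catalyst on enone 14 cannot be read from the structure; the ligand antipode (both come from the enantiomers of pipecolic acid) that gives the (R)-epoxide 15 is used.

## Route

TBS = tert-butyldimethylsilyl; TBSO = tert-butyldimethylsilyloxy.

Step 1
Reactants: 1 gallacetophenone [1-(2,3,4-trihydroxyphenyl)ethanone]; 2 prenyl bromide (1-bromo-3-methylbut-2-ene)
Product: 3 1-[2,3-dihydroxy-4-(3-methylbut-2-enyloxy)phenyl]ethanone
Conditions: NaHCO3 (1.5 equiv), DMF, 40 °C, argon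
Reagents that add atoms: none
Why: Williamson etherification; NaHCO3 ionises only the 4-OH, the most acidic phenol because it is para to the acetyl group, while the 2-OH is hydrogen-bonded to the ketone and the 3-OH is not conjugated with it, so a single prenyl group should go on O4.

Step 2
Reactants: 3 1-[2,3-dihydroxy-4-(3-methylbut-2-enyloxy)phenyl]ethanone
Product: 4 1-[2,3-bis(TBSO)-4-(3-methylbut-2-enyloxy)phenyl]ethanone
Conditions: TBSCl (3 equiv), imidazole, DMAP (cat.), DMF, 45 °C
Reagents that add atoms: tert-butyldimethylsilyl chloride, CC(C)(C)[Si](C)(C)Cl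
Why: Imidazole-promoted silylation of both remaining phenols; vicinal bis-TBS ethers of 2,3-dihydroxy-4-alkoxyaryl carbonyl compounds are well known, and capping O2 and O3 here leaves O4 as the only oxygen the next two steps can touch.

Step 3
Reactants: 4 1-[2,3-bis(TBSO)-4-(3-methylbut-2-enyloxy)phenyl]ethanone
Product: 7 1-[2,3-bis(TBSO)-4-hydroxy-5-(2-methylbut-3-en-2-yl)phenyl]ethanone, via ortho-dienone 5 (not isolated), via trimethylsilyl ether 6 (not isolated)
Conditions: N,O-bis(trimethylsilyl)acetamide (3 equiv), PhNEt2, 185 °C; then MeOH, citric acid (cat.), rt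
Reagents that add atoms: none
Why: Aromatic Claisen rearrangement; the prenyl ether shifts [3,3] to C5, the only free ortho position, with allylic inversion to give the 1,1-dimethylallyl group, and dienone 5 enolises. The silylating agent caps the new phenol as 6 as it forms, which should suppress the abnormal Claisen pathway, cyclisation onto the alkene and silyl migration between neighbouring oxygens; the labile aryl trimethylsilyl ether is cleaved by methanol on work-up.

Step 4
Reactants: 7 1-[2,3-bis(TBSO)-4-hydroxy-5-(2-methylbut-3-en-2-yl)phenyl]ethanone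
Product: 8 1-[2,3-bis(TBSO)-4-methoxy-5-(2-methylbut-3-en-2-yl)phenyl]ethanone
Conditions: MeOH (5 equiv), PPh3, diisopropyl azodicarboxylate, THF, 0 °C to rt
Reagents that add atoms: methanol, CO
Why: Mitsunobu O-methylation of the single free phenol, which is acidic because it is para to the acetyl group; the neutral conditions avoid carbonate bases that could strip the silyl ether ortho to the ketone or move the O3 silyl group, and a methyl group is small enough to reach the flanked oxygen.

Step 5
Reactants: 8 1-[2,3-bis(TBSO)-4-methoxy-5-(2-methylbut-3-en-2-yl)phenyl]ethanone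
Product: 9 1-[2,3-bis(TBSO)-4-methoxy-5-(2-methylbut-3-en-2-yl)phenyl]ethenyl trifluoromethanesulfonate
Conditions: LiN(SiMe3)2 (1.1 equiv), THF, –78 °C; then N-(5-chloropyridin-2-yl)bis(trifluoromethanesulfonyl)imide, –78 to –40 °C
Reagents that add atoms: N-(5-chloropyridin-2-yl)bis(trifluoromethanesulfonyl)imide, O=S(=O)(N(c1ccc(Cl)cn1)S(=O)(=O)C(F)(F)F)C(F)(F)F
Why: Kinetic enolisation of the methyl ketone and O-sulfonylation by a pyridyl triflimide that reacts with lithium enolates at –78 °C gives the 1-arylvinyl triflate; the low temperature and the lithium counter-ion should keep the enolate from taking the neighbouring silyl group.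

Step 6
Reactants: 10 2,4-dihydroxybenzaldehyde
Product: 11 2,4-bis(TBSO)benzaldehyde
Conditions: TBSCl (2.4 equiv), imidazole, DMF, 0 °C to rt
Reagents that add atoms: tert-butyldimethylsilyl chloride, CC(C)(C)[Si](C)(C)Cl
Why: Standard silylation of both phenols; the ortho silyl ether is the masked ring A nucleophile of the key step.

Step 7
Reactants: 9 1-[2,3-bis(TBSO)-4-methoxy-5-(2-methylbut-3-en-2-yl)phenyl]ethenyl trifluoromethanesulfonate; 11 2,4-bis(TBSO)benzaldehyde
Product: 13 rac-1-[2,4-bis(TBSO)phenyl]-2-[2,3-bis(TBSO)-4-methoxy-5-(2-methylbut-3-en-2-yl)phenyl]prop-2-en-1-ol, via alkenylchromium dichloride 12 (not isolated)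
Conditions: CrCl2 (4 equiv), NiCl2 (2 mol%), degassed DMF, rt
Reagents that add atoms: none
Why: Nozaki–Hiyama–Kishi coupling; zerovalent nickel inserts into the C–OTf bond, the alkenyl group passes to trivalent chromium (12) and adds to the aldehyde. The covalent C–Cr bond should not trigger the 1,4 O-to-C silyl shift expected of the corresponding vinyllithium, and the chromium alkoxide should not pull the ortho silyl group off ring A; the new carbinol centre is racemic and is erased in step 8.

Step 8
Reactants: 13 rac-1-[2,4-bis(TBSO)phenyl]-2-[2,3-bis(TBSO)-4-methoxy-5-(2-methylbut-3-en-2-yl)phenyl]prop-2-en-1-ol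
Product: 14 1-[2,4-bis(TBSO)phenyl]-2-[2,3-bis(TBSO)-4-methoxy-5-(2-methylbut-3-en-2-yl)phenyl]prop-2-en-1-one
Conditions: nPr4N[RuO4] (5 mol%), N-methylmorpholine N-oxide (1.5 equiv), 4 Å sieves, CH2Cl2, 0 °C to rt
Reagents that add atoms: none
Why: Ley–Griffith oxidation of a secondary alcohol that is both benzylic and allylic; the neutral medium spares the silyl ethers and the monosubstituted alkene, and the α-aryl enone is used at once because such enones dimerise on standing.

Step 9
Reactants: 14 1-[2,4-bis(TBSO)phenyl]-2-[2,3-bis(TBSO)-4-methoxy-5-(2-methylbut-3-en-2-yl)phenyl]prop-2-en-1-one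
Product: 17 (3R)-3-[2,3-bis(TBSO)-4-methoxy-5-(2-methylbut-3-en-2-yl)phenyl]-3,7-dihydroxychroman-4-one, via tetrasilyl epoxy ketone 15 (not isolated), via ring A diphenol epoxy ketone 16 (not isolated)
Conditions: chiral pipecolic-acid-derived N,N'-dioxide ligand with 2,6-diisopropylanilide arms (10 mol%), Sc(OTf)3 (10 mol%), 30% aq. H2O2 (2 equiv), THF, 0 °C; Me2S, 0 °C; then K2CO3, MeOH, 0 °C
Reagents that add atoms: hydrogen peroxide, OO
Why: The scandium-bound enone takes hydroperoxide at its unhindered terminal CH2 (Weitz–Scheffer addition) and the resulting enolate attacks the O–O bond in a 3-exo-tet closure to oxirane 15; C3 becomes stereogenic only in this closure, and the chiral N,N'-dioxide pocket around scandium decides which enolate face bonds to oxygen. The closest known reaction types are the catalytic asymmetric epoxidation of α-substituted vinyl ketones with H2O2 under chiral N,N'-dioxide–Sc(OTf)3 complexes and the phenoxide opening of an α,β-epoxy ketone that underlies the Algar–Flynn–Oyamada reaction. No base is present during the oxidation, so all four silyl ethers should stay on and the racemic oxa-Michael closure of a free ring A phenol onto the enone cannot compete. Dimethyl sulfide then destroys the remaining peroxide, which would otherwise degrade the 2,4-dihydroxyaryl ketone by Dakin oxidation once base is added. K2CO3 in methanol should cleave the two ring A silyl ethers first, because their phenoxides are stabilised by the ortho and para acyl group while the crowded, electron-rich ring B ethers react far more slowly; this gives 16. The C8a phenoxide then opens the oxirane at the primary CH2 in a 6-endo-tet closure, forming O1–C2 and ring C, while the C3–O bond is never broken, so the configuration set in the epoxidation is carried into 17 as (R). The required regioselectivity is secured by the substrate: the alternative 5-exo attack would need inversion at a fully substituted carbon flanked by an aryl group and a carbonyl, and the para phenoxide can reach neither carbon. The product has no hydrogen at C3, so neither β-elimination of the ring oxygen nor epimerisation can follow under the basic conditions.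

Step 10
Reactants: 17 (3R)-3-[2,3-bis(TBSO)-4-methoxy-5-(2-methylbut-3-en-2-yl)phenyl]-3,7-dihydroxychroman-4-one
Product: 18 (3R)-3-[2,3-dihydroxy-4-methoxy-5-(2-methylbut-3-en-2-yl)phenyl]-3,7-dihydroxychroman-4-one (CNP0274064.1)
Conditions: Bu4NF (2.5 equiv), AcOH (3 equiv), THF, 0 °C, argon
Reagents that add atoms: none
Why: Fluoride cleavage of the two aryl silyl ethers, buffered with acetic acid so that the liberated catechol is never a phenoxide exposed to air and the α-ketol never meets strong base; C3 has no hydrogen and is untouched.

## Compound list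

1 | gallacetophenone, 1-(2,3,4-trihydroxyphenyl)ethanone | CC(=O)c1ccc(O)c(O)c1O | starting material
2 | prenyl bromide, 1-bromo-3-methylbut-2-ene | CC(C)=CCBr | starting material
3 | 1-[2,3-dihydroxy-4-(3-methylbut-2-enyloxy)phenyl]ethanone | CC(=O)c1ccc(OCC=C(C)C)c(O)c1O | intermediate
4 | 1-[2,3-bis(TBSO)-4-(3-methylbut-2-enyloxy)phenyl]ethanone | CC(=O)c1ccc(OCC=C(C)C)c(O[Si](C)(C)C(C)(C)C)c1O[Si](C)(C)C(C)(C)C | intermediate
5 | rac-4-acetyl-2,3-bis(TBSO)-6-(2-methylbut-3-en-2-yl)cyclohexa-2,4-dien-1-one (Claisen dienone, not isolated) | CC(=O)C1=CC(C(C)(C)C=C)C(=O)C(O[Si](C)(C)C(C)(C)C)=C1O[Si](C)(C)C(C)(C)C | intermediate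
6 | 1-[2,3-bis(TBSO)-5-(2-methylbut-3-en-2-yl)-4-(trimethylsilyloxy)phenyl]ethanone (not isolated) | CC(=O)c1cc(C(C)(C)C=C)c(O[Si](C)(C)C)c(O[Si](C)(C)C(C)(C)C)c1O[Si](C)(C)C(C)(C)C | intermediate
7 | 1-[2,3-bis(TBSO)-4-hydroxy-5-(2-methylbut-3-en-2-yl)phenyl]ethanone | CC(=O)c1cc(C(C)(C)C=C)c(O)c(O[Si](C)(C)C(C)(C)C)c1O[Si](C)(C)C(C)(C)C | intermediate
8 | 1-[2,3-bis(TBSO)-4-methoxy-5-(2-methylbut-3-en-2-yl)phenyl]ethanone | CC(=O)c1cc(C(C)(C)C=C)c(OC)c(O[Si](C)(C)C(C)(C)C)c1O[Si](C)(C)C(C)(C)C | intermediate
9 | 1-[2,3-bis(TBSO)-4-methoxy-5-(2-methylbut-3-en-2-yl)phenyl]ethenyl trifluoromethanesulfonate | C=C(OS(=O)(=O)C(F)(F)F)c1cc(C(C)(C)C=C)c(OC)c(O[Si](C)(C)C(C)(C)C)c1O[Si](C)(C)C(C)(C)C | intermediate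
10 | 2,4-dihydroxybenzaldehyde | O=Cc1ccc(O)cc1O | starting material
11 | 2,4-bis(TBSO)benzaldehyde | O=Cc1ccc(O[Si](C)(C)C(C)(C)C)cc1O[Si](C)(C)C(C)(C)C | intermediate
12 | {1-[2,3-bis(TBSO)-4-methoxy-5-(2-methylbut-3-en-2-yl)phenyl]ethenyl}chromium dichloride (alkenyl complex of trivalent chromium, DMF-solvated, not isolated) | C=C([Cr](Cl)Cl)c1cc(C(C)(C)C=C)c(OC)c(O[Si](C)(C)C(C)(C)C)c1O[Si](C)(C)C(C)(C)C | intermediate
13 | rac-1-[2,4-bis(TBSO)phenyl]-2-[2,3-bis(TBSO)-4-methoxy-5-(2-methylbut-3-en-2-yl)phenyl]prop-2-en-1-ol | C=C(C(O)c1ccc(O[Si](C)(C)C(C)(C)C)cc1O[Si](C)(C)C(C)(C)C)c1cc(C(C)(C)C=C)c(OC)c(O[Si](C)(C)C(C)(C)C)c1O[Si](C)(C)C(C)(C)C | intermediate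
14 | 1-[2,4-bis(TBSO)phenyl]-2-[2,3-bis(TBSO)-4-methoxy-5-(2-methylbut-3-en-2-yl)phenyl]prop-2-en-1-one | C=CC(C)(C)c1cc(C(=C)C(=O)c2ccc(O[Si](C)(C)C(C)(C)C)cc2O[Si](C)(C)C(C)(C)C)c(O[Si](C)(C)C(C)(C)C)c(O[Si](C)(C)C(C)(C)C)c1OC | intermediate
15 | [2,4-bis(TBSO)phenyl]{(2R)-2-[2,3-bis(TBSO)-4-methoxy-5-(2-methylbut-3-en-2-yl)phenyl]oxiran-2-yl}methanone (not isolated) | C=CC(C)(C)c1cc([C@@]2(C(=O)c3ccc(O[Si](C)(C)C(C)(C)C)cc3O[Si](C)(C)C(C)(C)C)OC2)c(O[Si](C)(C)C(C)(C)C)c(O[Si](C)(C)C(C)(C)C)c1OC | intermediate
16 | (2,4-dihydroxyphenyl){(2R)-2-[2,3-bis(TBSO)-4-methoxy-5-(2-methylbut-3-en-2-yl)phenyl]oxiran-2-yl}methanone (not isolated) | C=CC(C)(C)c1cc([C@@]2(C(=O)c3ccc(O)cc3O)OC2)c(O[Si](C)(C)C(C)(C)C)c(O[Si](C)(C)C(C)(C)C)c1OC | intermediate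
17 | (3R)-3-[2,3-bis(TBSO)-4-methoxy-5-(2-methylbut-3-en-2-yl)phenyl]-3,7-dihydroxychroman-4-one | C=CC(C)(C)c1cc([C@@]2(O)COc3cc(O)ccc3C2=O)c(O[Si](C)(C)C(C)(C)C)c(O[Si](C)(C)C(C)(C)C)c1OC | intermediate
18 | (3R)-3-[2,3-dihydroxy-4-methoxy-5-(2-methylbut-3-en-2-yl)phenyl]-3,7-dihydroxychroman-4-one (CNP0274064.1) | C=CC(C)(C)c1cc([C@@]2(O)COc3cc(O)ccc3C2=O)c(O)c(O)c1OC | target

## Step count and risks

Total: 10 steps. Longest linear sequence: 9 steps (steps 1–5 and 7–10); step 6 is a one-step side branch.

**Step 9 (key step).** Facial selectivity in the oxirane closure may be poor, because the carbonyl is flanked by two twisted, ortho-substituted aryl groups and may sit badly in the catalyst pocket. Early loss of the ring A ortho silyl group would open the racemic oxa-Michael channel. A silyl shift from O2' to the new tertiary alkoxide would be harmless, since step 10 removes it. The fallback sets out from 13 and returns at 15. Sharpless kinetic resolution of the racemic allylic alcohol (Ti(OiPr)4, L-(+)-diisopropyl tartrate, tBuOOH, 4 Å sieves, CH2Cl2, –20 °C, stopped near half conversion) should convert one enantiomer into the epoxy alcohol (S)-[2,4-bis(TBSO)phenyl]{(2R)-2-[2,3-bis(TBSO)-4-methoxy-5-(2-methylbut-3-en-2-yl)phenyl]oxiran-2-yl}methanol F1. The tartrate fixes the oxirane carbon as (R) by the usual facial rule. Oxidation of the carbinol (nPr4N[RuO4], N-methylmorpholine N-oxide) erases the second centre and gives 15, which then goes through the K2CO3/MeOH stage of step 9. The price is half of 13 and exposure of an aryl oxirane to a Lewis acidic alkoxide of tetravalent titanium.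

**Step 3.** At 185 °C the silyl groups may migrate or be lost, and the abnormal Claisen pathway or cyclisation onto the alkene may compete if trapping of the phenol is slow. The fallback sets out from 3 and returns at 8. The unsilylated prenyl ether is rearranged under acylating conditions (Ac2O, NaOAc, PhNEt2, 180 °C) to 1-[2,3,4-triacetoxy-5-(2-methylbut-3-en-2-yl)phenyl]ethanone F2. K2CO3 in MeOH frees 1-[2,3,4-trihydroxy-5-(2-methylbut-3-en-2-yl)phenyl]ethanone F3. Borate-templated methylation (Na2B4O7, aq. NaOH, Me2SO4), the method that methylates gallacetophenone itself at O4, gives 1-[2,3-dihydroxy-4-methoxy-5-(2-methylbut-3-en-2-yl)phenyl]ethanone F4. TBSCl and imidazole then give 8. This also answers a failure of the methylation in step 4.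

**Step 5.** The ortho silyl group may transfer to the enolate oxygen, and the electron-rich vinyl triflate may eliminate to the aryl alkyne or ionise during isolation. The fallback sets out from 8 and returns at 13. Hydrazine hydrate (Et3N, EtOH) gives the hydrazone of 8, 1-[2,3-bis(TBSO)-4-methoxy-5-(2-methylbut-3-en-2-yl)phenyl]ethanone hydrazone F5. Iodine and tetramethylguanidine in THF (Barton vinyl iodide synthesis) give 1-(1-iodoethenyl)-2,3-bis(TBSO)-4-methoxy-5-(2-methylbut-3-en-2-yl)benzene F6. F6 enters the CrCl2/NiCl2 coupling of step 7 with 11, through 12, to give 13.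

**Step 7.** Addition of the hindered alkenylchromium species to an electron-rich, ortho-substituted aldehyde may be slow, so that reductive homocoupling or protodemetalation takes over. The fallback sets out from 8 by way of the iodide F6 of the preceding fallback and returns at 13. Iodine–magnesium exchange with iPrMgCl·LiCl (THF, –30 °C) gives {1-[2,3-bis(TBSO)-4-methoxy-5-(2-methylbut-3-en-2-yl)phenyl]ethenyl}magnesium chloride F7, which adds to 11 at –78 °C. A carbon–magnesium bond is more nucleophilic than carbon–chromium, yet far less prone to the O-to-C silyl shift than carbon–lithium.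

## Further compounds

F1 | step 9 | (S)-[2,4-bis(TBSO)phenyl]{(2R)-2-[2,3-bis(TBSO)-4-methoxy-5-(2-methylbut-3-en-2-yl)phenyl]oxiran-2-yl}methanol | C=CC(C)(C)c1cc([C@@]2([C@@H](O)c3ccc(O[Si](C)(C)C(C)(C)C)cc3O[Si](C)(C)C(C)(C)C)OC2)c(O[Si](C)(C)C(C)(C)C)c(O[Si](C)(C)C(C)(C)C)c1OC
F2 | step 3 | 1-[2,3,4-triacetoxy-5-(2-methylbut-3-en-2-yl)phenyl]ethanone | CC(=O)c1cc(C(C)(C)C=C)c(OC(C)=O)c(OC(C)=O)c1OC(C)=O
F3 | step 3 | 1-[2,3,4-trihydroxy-5-(2-methylbut-3-en-2-yl)phenyl]ethanone | CC(=O)c1cc(C(C)(C)C=C)c(O)c(O)c1O
F4 | step 3 | 1-[2,3-dihydroxy-4-methoxy-5-(2-methylbut-3-en-2-yl)phenyl]ethanone | CC(=O)c1cc(C(C)(C)C=C)c(OC)c(O)c1O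
F5 | step 5 | 1-[2,3-bis(TBSO)-4-methoxy-5-(2-methylbut-3-en-2-yl)phenyl]ethanone hydrazone | CC(=NN)c1cc(C(C)(C)C=C)c(OC)c(O[Si](C)(C)C(C)(C)C)c1O[Si](C)(C)C(C)(C)C
F6 | step 5 | 1-(1-iodoethenyl)-2,3-bis(TBSO)-4-methoxy-5-(2-methylbut-3-en-2-yl)benzene | C=C(I)c1cc(C(C)(C)C=C)c(OC)c(O[Si](C)(C)C(C)(C)C)c1O[Si](C)(C)C(C)(C)C
F7 | step 7 | {1-[2,3-bis(TBSO)-4-methoxy-5-(2-methylbut-3-en-2-yl)phenyl]ethenyl}magnesium chloride | C=C([Mg]Cl)c1cc(C(C)(C)C=C)c(OC)c(O[Si](C)(C)C(C)(C)C)c1O[Si](C)(C)C(C)(C)C
A1 | alternative 1 | 2-diazo-1-[2-fluoro-4-(TBSO)phenyl]-2-[2,3-bis(TBSO)-4-methoxy-5-(2-methylbut-3-en-2-yl)phenyl]ethanone | C=CC(C)(C)c1cc(C(=[N+]=[N-])C(=O)c2ccc(O[Si](C)(C)C(C)(C)C)cc2F)c(O[Si](C)(C)C(C)(C)C)c(O[Si](C)(C)C(C)(C)C)c1OC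
A2 | alternative 1 | (2R)-1-[2-fluoro-4-(TBSO)phenyl]-3-hydroxy-2-(4-methoxybenzyloxy)-2-[2,3-bis(TBSO)-4-methoxy-5-(2-methylbut-3-en-2-yl)phenyl]propan-1-one | C=CC(C)(C)c1cc([C@@](C(=O)c2ccc(O[Si](C)(C)C(C)(C)C)cc2F)(OCc3ccc(OC)cc3)CO)c(O[Si](C)(C)C(C)(C)C)c(O[Si](C)(C)C(C)(C)C)c1OC
A3 | alternative 2 | 3,10-bis(TBSO)-9-methoxy-8-(2-methylbut-3-en-2-yl)-6H-benzofuro[3,2-c]chromene (pterocarpene) | C=CC(C)(C)c1cc2c(c(O[Si](C)(C)C(C)(C)C)c1OC)oc1c2COc2cc(O[Si](C)(C)C(C)(C)C)ccc21
A4 | alternative 2 | (3R)-7-(TBSO)-3-hydroxy-3-[2-hydroxy-3-(TBSO)-4-methoxy-5-(2-methylbut-3-en-2-yl)phenyl]chroman-4-one | C=CC(C)(C)c1cc([C@@]2(O)COc3cc(O[Si](C)(C)C(C)(C)C)ccc3C2=O)c(O)c(O[Si](C)(C)C(C)(C)C)c1OC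
A5 | alternative 3 | 2-{2-[2,3-bis(TBSO)-4-methoxy-5-(2-methylbut-3-en-2-yl)phenyl]-2-oxoethoxy}-4-(TBSO)benzaldehyde | C=CC(C)(C)c1cc(C(=O)COc2cc(O[Si](C)(C)C(C)(C)C)ccc2C=O)c(O[Si](C)(C)C(C)(C)C)c(O[Si](C)(C)C(C)(C)C)c1OC
A6 | alternative 3 | (3R)-7-(TBSO)-3-[2,3-bis(TBSO)-4-methoxy-5-(2-methylbut-3-en-2-yl)phenyl]-3-hydroxychroman-4-one | C=CC(C)(C)c1cc([C@@]2(O)COc3cc(O[Si](C)(C)C(C)(C)C)ccc3C2=O)c(O[Si](C)(C)C(C)(C)C)c(O[Si](C)(C)C(C)(C)C)c1OC
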